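**Retrosynthetic overview**

1. The ester C–O bond is cut last: the hydroazulenyl methanol is joined to unprotected vanillic acid by a Mitsunobu reaction.
2. The tetrasubstituted C1=C8a double bond and the isopropyl group come from a C1 ketone (conjugate hydride addition, enolate triflation, iron-catalysed isopropyl coupling). The C5 hydrogen replaces a trimethylsilyl group that steers the cycloaddition and leaves together with the oxygen protecting group.
3. The seven-membered ring is made by a rhodium-catalysed intermolecular (5+2) cycloaddition of a 1-vinylbicyclo[3.1.0]hexanol with a silylated propargyl ether. It forms C4–C5 and C6–C7 and opens the three-membered ring.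
4. Enabling feature: in the cycloheptene ring the C5=C6 double bond (C6 carries the CH2O group) lies between two CH2 groups (C4, C7). The other five ring carbons C7–C8–C8a–C3a–C4 map onto a vinyl group (C7, C8) on a cyclopropane (C8a, C3a, C4) fused to the cyclopentane across C8a–C3a. C3a is quaternary, so it offers no hydrogen for β-hydride elimination and no bond to it is broken, and C1 next to C8a can carry oxygen.
5. Ring order: cyclopentene (purchased) → cyclopropane (step 3; C3a set by hydroxyl-directed cyclopropanation after a CBS reduction) → cycloheptadiene (step 5; cyclopropane consumed).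

Key step: step 5

Remark on numbering: the bicyclic core is numbered as a hydroazulene: C1 (sp2, isopropyl), C2, C3, C3a (quaternary, methyl), C4, C5 (=CH), C6 (carries CH2O), C7, C8, C8a. The only stereocentre of the target, C3a, is R.
Assumption: the (S)-configured CBS catalyst is taken to give the (1R)-alcohol, by the usual model with the bromoalkenyl arm of the enone as the large group.

**Step 1**
Reactants: 1 2-bromo-3-methylcyclopent-2-en-1-one
Product: 2 (1R)-2-bromo-3-methylcyclopent-2-en-1-ol
Conditions: (S)-2-methyl-CBS-oxazaborolidine (10 mol%), BH3·SMe2, THF, −20 °C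
Reagents that add atoms: none
Why: Corey–Bakshi–Shibata reduction, in which the oxazaborolidine binds the ketone with the bromoalkenyl arm as the large group and delivers hydride to one face, should set the (R)-carbinol centre that later relays its configuration to the quaternary carbon.

**Step 2**
Reactants: 2 (1R)-2-bromo-3-methylcyclopent-2-en-1-ol
Product: 3 (1R)-3-methyl-2-vinylcyclopent-2-en-1-ol
Conditions: vinylboronic acid pinacol ester, Pd(dppf)Cl2 (5 mol%), K2CO3, 1,4-dioxane/H2O, 80 °C
Reagents that add atoms: vinylboronic acid pinacol ester, C=CB1OC(C)(C)C(C)(C)O1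
Why: Suzuki–Miyaura coupling of a cyclic alkenyl bromide with a vinylboronate tolerates the free allylic hydroxyl under basic conditions and does not touch the carbinol centre.

**Step 3**
Reactants: 3 (1R)-3-methyl-2-vinylcyclopent-2-en-1-ol
Product: 4 (1R,2R,5R)-5-methyl-1-vinylbicyclo[3.1.0]hexan-2-ol (hydroxyl cis to the cyclopropane CH2)
Conditions: Et2Zn (2.2 equiv), CH2I2 (2.2 equiv), CH2Cl2, −15 → 0 °C
Reagents that add atoms: diiodomethane, ICI
Why: In this hydroxyl-directed Simmons–Smith cyclopropanation (Furukawa variant) the zinc alkoxide should deliver the carbenoid to the electron-rich tetrasubstituted ring alkene on the face of the oxygen, so both new centres (C1 and the methyl-bearing C5) form cis to the hydroxyl, while the less nucleophilic vinyl group, which is only homoallylic to the oxygen, is left.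

**Step 4**
Reactants: 5 3-(trimethylsilyl)prop-2-yn-1-ol
Product: 6 tert-butyldimethyl{[3-(trimethylsilyl)prop-2-yn-1-yl]oxy}silane
Conditions: TBSCl, imidazole, CH2Cl2, 0 °C → rt
Reagents that add atoms: tert-butyldimethylsilyl chloride, CC(C)(C)[Si](C)(C)Cl
Why: Imidazole-promoted silylation of a primary propargylic alcohol is routine and protects the oxygen against the hydride and triflating reagents used later.

**Step 5**
Reactants: 4 (1R,2R,5R)-5-methyl-1-vinylbicyclo[3.1.0]hexan-2-ol; 6 tert-butyldimethyl{[3-(trimethylsilyl)prop-2-yn-1-yl]oxy}silane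
Product: 7 (1R,3aR)-6-{[(tert-butyldimethylsilyl)oxy]methyl}-3a-methyl-5-(trimethylsilyl)-1,2,3,3a,4,7-hexahydroazulen-1-ol
Conditions: [Rh(CO)2Cl]2 (5 mol%), 6 (1.5 equiv), ClCH2CH2Cl, 80 °C
Reagents that add atoms: none
Why: [Rh(CO)2Cl]2 binds the vinyl group of 4 and inserts into the less substituted cyclopropane bond C1–C6 (bicyclohexane numbering) to give a σ-alkyl π-allyl rhodacycle of trivalent rhodium; alkyne 6 then inserts into the rhodium–allyl bond at the former vinyl terminus (new bond C6–C7, hydroazulene numbering), and C(sp2)–C(sp3) reductive elimination with the former cyclopropane methylene makes C4–C5 and returns monovalent rhodium. The closest known reaction type is the rhodium-catalysed intermolecular (5+2) cycloaddition of 1-substituted vinylcyclopropanes with alkynes, which tolerates free hydroxyl groups. The cycloheptadiene ring is closed as a two-bond (5+2) annulation, the second bond by reductive elimination from an eight-membered rhodacycle, and the three-membered ring is consumed. No new stereocentre is formed: C3a keeps the configuration from step 3 because none of its bonds is broken, and the carbinol centre is carried along. The step needs three selectivities: cleavage of C1–C6 and not C1–C5 (C5 is quaternary, so the alternative would need a tertiary alkylrhodium), no β-hydride elimination (the carbon next to the rhodium-bound methylene is the hydrogen-free C3a), and one alkyne orientation, which the bulky trimethylsilyl group should secure by sitting away from the first-formed bond and on the rhodium-bound carbon, so that silicon ends at C5 and the silyloxymethyl group at C6.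

**Step 6**
Reactants: 7 (1R,3aR)-6-{[(tert-butyldimethylsilyl)oxy]methyl}-3a-methyl-5-(trimethylsilyl)-1,2,3,3a,4,7-hexahydroazulen-1-ol
Product: 8 (3aR)-6-{[(tert-butyldimethylsilyl)oxy]methyl}-3a-methyl-5-(trimethylsilyl)-3,3a,4,7-tetrahydroazulen-1(2H)-one
Conditions: Dess–Martin periodinane, CH2Cl2, 0 °C → rt
Reagents that add atoms: none
Why: Dess–Martin oxidation of the secondary allylic alcohol should give the enone under mild conditions that leave the silyl ether, the vinylsilane and the skipped diene in place, and it removes the carbinol stereocentre once it has done its work.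

**Step 7**
Reactants: 8 (3aR)-6-{[(tert-butyldimethylsilyl)oxy]methyl}-3a-methyl-5-(trimethylsilyl)-3,3a,4,7-tetrahydroazulen-1(2H)-one
Product: 10 (3aR)-6-{[(tert-butyldimethylsilyl)oxy]methyl}-3a-methyl-5-(trimethylsilyl)-2,3,3a,4,7,8-hexahydroazulen-1-yl trifluoromethanesulfonate, via lithium enolate 9 (not isolated)
Conditions: LiBH(s-Bu)3 (L-Selectride, 1.1 equiv), THF, −78 °C; then PhNTf2, −78 → 0 °C
Reagents that add atoms: N-phenylbis(trifluoromethanesulfonimide), O=S(=O)(N(c1ccccc1)S(=O)(=O)C(F)(F)F)C(F)(F)F
Why: Conjugate hydride addition to the fixed s-cis enone should put hydrogen on C8 and generate the C1–C8a enolate regiospecifically, and O-sulfonylation of that enolate (reductive enolate triflation) locks the tetrasubstituted double bond in its final position.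

**Step 8**
Reactants: 10 (3aR)-6-{[(tert-butyldimethylsilyl)oxy]methyl}-3a-methyl-5-(trimethylsilyl)-2,3,3a,4,7,8-hexahydroazulen-1-yl trifluoromethanesulfonate
Product: 11 tert-butyl{[(3aR)-1-isopropyl-3a-methyl-5-(trimethylsilyl)-2,3,3a,4,7,8-hexahydroazulen-6-yl]methoxy}dimethylsilane
Conditions: i-PrMgCl (2 equiv), Fe(acac)3 (10 mol%), THF/NMP, −30 °C
Reagents that add atoms: isopropylmagnesium chloride, CC(C)[Mg]Cl
Why: Iron-catalysed Kumada-type cross-coupling of alkenyl triflates with alkyl Grignard reagents is fast at low temperature, accepts secondary alkyl groups and leaves silyl ethers and vinylsilanes alone, so isopropyl should replace the triflate with the double bond kept in place.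

**Step 9**
Reactants: 11 tert-butyl{[(3aR)-1-isopropyl-3a-methyl-5-(trimethylsilyl)-2,3,3a,4,7,8-hexahydroazulen-6-yl]methoxy}dimethylsilane
Product: 14 [(3aR)-1-isopropyl-3a-methyl-2,3,3a,4,7,8-hexahydroazulen-6-yl]methanol, via silyl alcohol 12 (not isolated), via trimethylsilyl ether 13 (not isolated)
Conditions: Bu4NF (5 equiv), THF, rt → 65 °C
Reagents that add atoms: none
Why: Fluoride first cleaves the primary silyl ether, the cis-disposed alkoxide then attacks the neighbouring vinylsilane silicon (five-membered siliconate, Brook-type 1,4 carbon-to-oxygen silyl shift with protonation of C5 under retention) and fluoride removes the resulting O-silyl group, a known hydroxyl-assisted protodesilylation of (Z)-γ-silyl allylic alcohols that needs no acid that could move the double bonds.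

**Step 10**
Reactants: 14 [(3aR)-1-isopropyl-3a-methyl-2,3,3a,4,7,8-hexahydroazulen-6-yl]methanol; 15 4-hydroxy-3-methoxybenzoic acid (vanillic acid)
Product: 16 [(3aR)-1-isopropyl-3a-methyl-2,3,3a,4,7,8-hexahydroazulen-6-yl]methyl 4-hydroxy-3-methoxybenzoate (target)
Conditions: PPh3, DIAD, 15 (1.5 equiv), THF, 0 °C → rt
Reagents that add atoms: none
Why: Mitsunobu esterification activates the primary allylic alcohol and uses the carboxylic acid, far more acidic than the phenol, as the nucleophile, so unprotected vanillic acid should be alkylated chemoselectively at the carboxylate, as in Mitsunobu esterifications of unprotected hydroxycinnamic acids.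

**Compound list**

1 | 2-bromo-3-methylcyclopent-2-en-1-one | CC1=C(Br)C(=O)CC1 | starting material
2 | (1R)-2-bromo-3-methylcyclopent-2-en-1-ol | BrC1=C(C)CC[C@H]1O | intermediate
3 | (1R)-3-methyl-2-vinylcyclopent-2-en-1-ol | C=CC1=C(C)CC[C@H]1O | intermediate
4 | (1R,2R,5R)-5-methyl-1-vinylbicyclo[3.1.0]hexan-2-ol | C=C[C@]12C[C@@]1(C)CC[C@H]2O | intermediate
5 | 3-(trimethylsilyl)prop-2-yn-1-ol | C[Si](C)(C)C#CCO | starting material
6 | tert-butyldimethyl{[3-(trimethylsilyl)prop-2-yn-1-yl]oxy}silane | CC(C)(C)[Si](C)(C)OCC#C[Si](C)(C)C | intermediate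
7 | (1R,3aR)-6-{[(tert-butyldimethylsilyl)oxy]methyl}-3a-methyl-5-(trimethylsilyl)-1,2,3,3a,4,7-hexahydroazulen-1-ol | CC(C)(C)[Si](C)(C)OCC1=C([Si](C)(C)C)C[C@@]2(C)CC[C@@H](O)C2=CC1 | intermediate
8 | (3aR)-6-{[(tert-butyldimethylsilyl)oxy]methyl}-3a-methyl-5-(trimethylsilyl)-3,3a,4,7-tetrahydroazulen-1(2H)-one | CC(C)(C)[Si](C)(C)OCC1=C([Si](C)(C)C)C[C@@]2(C)CCC(=O)C2=CC1 | intermediate
9 | lithium (3aR)-6-{[(tert-butyldimethylsilyl)oxy]methyl}-3a-methyl-5-(trimethylsilyl)-2,3,3a,4,7,8-hexahydroazulen-1-olate | CC(C)(C)[Si](C)(C)OCC1=C([Si](C)(C)C)C[C@@]2(C)CCC([O-])=C2CC1.[Li+] | intermediate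
10 | (3aR)-6-{[(tert-butyldimethylsilyl)oxy]methyl}-3a-methyl-5-(trimethylsilyl)-2,3,3a,4,7,8-hexahydroazulen-1-yl trifluoromethanesulfonate | CC(C)(C)[Si](C)(C)OCC1=C([Si](C)(C)C)C[C@@]2(C)CCC(OS(=O)(=O)C(F)(F)F)=C2CC1 | intermediate
11 | tert-butyl{[(3aR)-1-isopropyl-3a-methyl-5-(trimethylsilyl)-2,3,3a,4,7,8-hexahydroazulen-6-yl]methoxy}dimethylsilane | CC(C)(C)[Si](C)(C)OCC1=C([Si](C)(C)C)C[C@@]2(C)CCC(C(C)C)=C2CC1 | intermediate
12 | [(3aR)-1-isopropyl-3a-methyl-5-(trimethylsilyl)-2,3,3a,4,7,8-hexahydroazulen-6-yl]methanol | OCC1=C([Si](C)(C)C)C[C@@]2(C)CCC(C(C)C)=C2CC1 | intermediate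
13 | {[(3aR)-1-isopropyl-3a-methyl-2,3,3a,4,7,8-hexahydroazulen-6-yl]methoxy}trimethylsilane | C[Si](C)(C)OCC1=CC[C@@]2(C)CCC(C(C)C)=C2CC1 | intermediate
14 | [(3aR)-1-isopropyl-3a-methyl-2,3,3a,4,7,8-hexahydroazulen-6-yl]methanol | OCC1=CC[C@@]2(C)CCC(C(C)C)=C2CC1 | intermediate
15 | 4-hydroxy-3-methoxybenzoic acid (vanillic acid) | COc1cc(C(=O)O)ccc1O | starting material
16 | [(3aR)-1-isopropyl-3a-methyl-2,3,3a,4,7,8-hexahydroazulen-6-yl]methyl 4-hydroxy-3-methoxybenzoate | COc1cc(C(=O)OCC2=CC[C@@]3(C)CCC(C(C)C)=C3CC2)ccc1O | target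

**Step count and risks**

Total steps: 10. Longest linear sequence: 9 steps (1 → 2 → 3 → 4 → 7 → 8 → 10 → 11 → 14 → 16; step 4 is a one-step side branch).

Steps most likely to fail:

Step 5. What may go wrong is slow insertion of the hindered silylalkyne, or insertion with the two alkyne substituents the other way round, which would put silicon at C6 and the oxymethyl group at C5. The fallback sets out from 4 and uses ethyl 3-(trimethylsilyl)propiolate as the two-carbon partner ([Rh(CO)2Cl]2, ClCH2CH2Cl, 80 °C). This alkyne is electron-poor and therefore a more reactive partner. Its ester group prefers the carbon that makes the first bond while silicon prefers the rhodium-bound carbon, so an electronic and a steric bias point the same way. This should give ethyl (1R,3aR)-1-hydroxy-3a-methyl-5-(trimethylsilyl)-1,2,3,3a,4,7-hexahydroazulene-6-carboxylate F1. Dess–Martin oxidation would convert it into ethyl (3aR)-3a-methyl-1-oxo-5-(trimethylsilyl)-1,2,3,3a,4,7-hexahydroazulene-6-carboxylate F2. LiBH(s-Bu)3 and then PhNTf2 would lead through the lithium enolate F3 to the enol triflate F4. i-PrMgCl with Fe(acac)3 at −30 °C, a coupling fast enough to spare the ester, would give the isopropyl ester F5. Reduction of F5 with i-Bu2AlH (CH2Cl2, −78 °C) would give silyl alcohol 12, where the route is rejoined; 12 is then desilylated to 14 with Bu4NF as in step 9.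

Step 8. What may go wrong is slow oxidative addition at the hindered tetrasubstituted triflate, with reduction of the triflate or isomerisation of the isopropyl group through β-hydride elimination. The fallback sets out from 10 and couples an sp2 partner instead: Suzuki–Miyaura reaction with isopropenylboronic acid pinacol ester (Pd(PPh3)4, K3PO4, 1,4-dioxane/H2O, 80 °C) should give tert-butyl{[(3aR)-1-isopropenyl-3a-methyl-5-(trimethylsilyl)-2,3,3a,4,7,8-hexahydroazulen-6-yl]methoxy}dimethylsilane F6. Diimide (2-nitrobenzenesulfonylhydrazide, Et3N, CH2Cl2, rt) should then reduce only the 1,1-disubstituted double bond, not the tetrasubstituted alkene or the vinylsilane, and return to the route at 11.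

Step 7. What may go wrong is hydride attack at the carbonyl carbon in competition with conjugate delivery, or incomplete O-sulfonylation of the hindered enolate. The fallback sets out from 8 and separates the two events: RhCl(PPh3)3-catalysed 1,4-hydrosilylation with PhMe2SiH (benzene, 50 °C) should give the dimethylphenylsilyl enol ether F7 with the double bond already at C1–C8a. MeLi (THF, 0 °C) would cleave it to lithium enolate 9, where the route is rejoined and the enolate is triflated with PhNTf2 to 10.

**Further compounds**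

F1 | step 5 | ethyl (1R,3aR)-1-hydroxy-3a-methyl-5-(trimethylsilyl)-1,2,3,3a,4,7-hexahydroazulene-6-carboxylate | CCOC(=O)C1=C([Si](C)(C)C)C[C@@]2(C)CC[C@@H](O)C2=CC1
F2 | step 5 | ethyl (3aR)-3a-methyl-1-oxo-5-(trimethylsilyl)-1,2,3,3a,4,7-hexahydroazulene-6-carboxylate | CCOC(=O)C1=C([Si](C)(C)C)C[C@@]2(C)CCC(=O)C2=CC1
F3 | step 5 | lithium (3aR)-6-(ethoxycarbonyl)-3a-methyl-5-(trimethylsilyl)-2,3,3a,4,7,8-hexahydroazulen-1-olate | CCOC(=O)C1=C([Si](C)(C)C)C[C@@]2(C)CCC([O-])=C2CC1.[Li+]
F4 | step 5 | ethyl (3aR)-3a-methyl-1-{[(trifluoromethyl)sulfonyl]oxy}-5-(trimethylsilyl)-2,3,3a,4,7,8-hexahydroazulene-6-carboxylate | CCOC(=O)C1=C([Si](C)(C)C)C[C@@]2(C)CCC(OS(=O)(=O)C(F)(F)F)=C2CC1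
F5 | step 5 | ethyl (3aR)-1-isopropyl-3a-methyl-5-(trimethylsilyl)-2,3,3a,4,7,8-hexahydroazulene-6-carboxylate | CCOC(=O)C1=C([Si](C)(C)C)C[C@@]2(C)CCC(C(C)C)=C2CC1
F6 | step 8 | tert-butyl{[(3aR)-1-isopropenyl-3a-methyl-5-(trimethylsilyl)-2,3,3a,4,7,8-hexahydroazulen-6-yl]methoxy}dimethylsilane | CC(C)(C)[Si](C)(C)OCC1=C([Si](C)(C)C)C[C@@]2(C)CCC(C(C)=C)=C2CC1
F7 | step 7 | tert-butyl{[(3aR)-1-{[dimethyl(phenyl)silyl]oxy}-3a-methyl-5-(trimethylsilyl)-2,3,3a,4,7,8-hexahydroazulen-6-yl]methoxy}dimethylsilane | CC(C)(C)[Si](C)(C)OCC1=C([Si](C)(C)C)C[C@@]2(C)CCC(O[Si](C)(C)c3ccccc3)=C2CC1
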